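# Total synthesis proposal: sargachromanol C

## Analysis of the target

Sargachromanol C (13, C27H40O3) is a 6-hydroxy-8-methylchroman. Aromatic ring A (C4a, C5, C6, C7, C8, C8a) is fused to dihydropyran ring B (O1, C2, C3, C4, C4a, C8a). C2 carries a methyl group and a sixteen-carbon chain C1'–C12' with the alkenes C3'=C4' (E), C7'=C8' (E) and the terminal isopropylidene C11'=C12'.

There are two stereocentres. C2 (R) is a fully substituted ether carbon whose three carbon arms (CH3, C3H2, C1'H2) differ little near the centre. C9' (R) is a secondary carbinol, allylic to C7'=C8' and homoallylic to C11'=C12'. They lie nine bonds apart, so neither can direct the other and the epimers cannot be expected to separate. Each centre therefore needs its own high level of absolute control.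

The array C7'=C8'–C9'(OH)–C10'–C11'=C12' is a 1,5-dien-3-ol that ionises in acid and can undergo oxy-Cope rearrangement under strong base. All three alkenes invite cationic cyclisation, and the free chromanol is easily oxidised to a quinone. The difficulty is selectivity rather than size: ring B must be closed on a quaternary stereocentre in the presence of a polyene, and two E-trisubstituted alkenes must be geometrically pure.

The route is built on the contiguous triad C8(CH3)–C8a(O1)–C4a(C4) on ring A, with the C6 oxygen para to C8a. C4a is meta to the C6 oxygen, so electrophilic substitution cannot reach it. It is, however, the only free position ortho to C8a, because the C8 methyl group blocks the other. This is the ipso/ortho pattern of a Catellani reaction on an ortho-methyl aryl iodide. Because C2 bears no hydrogen, its alkoxide can sit on palladium without β-hydride elimination.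

## Retrosynthetic reasoning

**13 ⇒ 12 (O–Si at C6).** The phenol is unmasked last. A free chromanol would not survive the oxidants and the metal catalysts used on the chain. The forward step only has to cleave an aryl silyl ether under buffered, non-basic conditions that leave the 1,5-dien-3-ol alone.

**12 ⇒ 11 (C11'=C12').** Prenyl-metal reagents add to aldehydes through their γ-carbon and would give the branched 1,1-dimethylallyl carbinol, not the linear chain. The C5 terminus is therefore split into an allyl group, whose enantioselective delivery is well understood, and an isopropylidene cap exchanged in by cross metathesis. The forward reaction must engage only the single monosubstituted alkene of 11.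

**11 ⇒ 9 (C9'–C10').** This is the one C–C bond at C9' whose formation starts from a stable carbonyl partner, the E-enal 9, in which C7'=C8' is already fixed. Cutting C8'–C9' instead would need a labile β,γ-unsaturated aldehyde and a regiodefined trisubstituted alkenyl metal. The forward step must deliver allyl to the Re face under pure catalyst control.

**9 ⇒ 7 (C9'–O).** The oxygen at C9' is introduced by C–H oxidation of the E-methyl group of the terminal isopropylidene of 7. Compound 7 can then carry an unfunctionalised chain, and the E geometry of C7'=C8' follows from the mechanism of the oxidation.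

**7 ⇒ 4 + 6 (C4–C4a and O1–C8a, key step).** Both bonds that tie ring B to ring A are cut at once.
- O1 stays with the terpene half, so the C2–O bond, and with it the stereocentre, is never made or broken during ring closure.
- Cutting O1–C2, as biosynthesis does, would force ring closure and face selection at a trisubstituted alkene into one event.
- The precursors are far simpler than 7: 6 is a monocyclic aryl iodide without any group at C4a, and 4 is an acyclic γ-bromo tertiary alcohol.
- The forward reaction must alkylate the ortho C–H bond of 6 with the C–Br terminus of 4 and then end at the ipso carbon by C–O bond formation. Fragment union and ring closure thus become one operation.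

**4 ⇒ 3 ⇒ 2 ⇒ 1 (C–Br, C3–H, epoxide).**
- Bromide 4 comes from the primary hydroxyl of diol 3.
- Diol 3 comes from hydroxyl-directed hydride opening of epoxy alcohol 2.
- Epoxy alcohol 2 comes from asymmetric epoxidation of farnesol 1.
- Farnesol 1 already holds every carbon from C4 to C9' and both alkene geometries. Its allylic alcohol is the handle that lets one reliable catalytic step set C2.

**6 ⇒ 5 (O–Si).** The aryl iodide 5 is bought and only needs its phenol masked with a group that withstands hot carbonate and falls to fluoride.

## Alternatives that were turned down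

**Alternative 1:** the textbook route cuts the allyl–allyl seam C5'–C6' and treats the chroman as a separately made enantiopure building block.
- *Forward key step:* the lithiated allylic sulfone A1 (C6'–C12', C9' as silyl ether) is alkylated by the chroman allylic bromide A2 (C2–C5') to give sulfone A3. Palladium-catalysed hydride desulfonylation follows.
- *Why turned down:*
  - The coupling makes one unstrained σ-bond and neither a ring nor a stereocentre.
  - Each half still needs its own asymmetric step and several functional-group changes.
  - The sulfonyl group costs steps to put on and take off.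
  - Its removal runs through a π-allylpalladium species next to the C9' oxygen. Hydride can be delivered at either terminus there, and the C9' oxygen is itself an allylic leaving group. This puts the position and geometry of C7'=C8' at risk.
  - The step count would be well above that of the chosen route.

**Alternative 2:** the biomimetic route cuts only O1–C2.
- *Forward key step:* a cyclase-like, protonation-initiated 6-endo hydroalkoxylation of the open-chain hydroquinone A4 with a confined chiral Brønsted acid. This would set C2 and close ring B together.
- *Why turned down:*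
  - The acid would have to pick C2=C3 out of four trisubstituted alkenes of similar basicity.
  - Protonation at C11'=C12' opens a cation–olefin cyclisation onto C7'=C8'.
  - The allylic C9' hydroxyl ionises more readily than an alkene is protonated.
  - Face discrimination at C2 rests on the small difference between CH3 and CH2.
  - A4 itself needs a regiocontrolled C-allylation ortho to the more hindered hydroxyl group.

**Alternative 3:** this route cuts C3–C4 and O1–C2 together.
- *Forward key step:* an inverse-demand hetero-Diels–Alder reaction of the ortho-quinone methide A5 with the 1,1-disubstituted terminal alkene of triene A6, giving chroman A7. It also forms two bonds and ring B in one step, with the right regiochemistry (oxygen to the more substituted carbon).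
- *Why turned down:*
  - C2 would arise from an unactivated alkene whose faces differ only by CH3 versus CH2R, with no binding site for a chiral catalyst. A7 would therefore be racemic and need a resolution.
  - The two trisubstituted alkenes of A6 are at least as nucleophilic as the terminal one.
  - A5 is prone to self-dimerisation.

Key step: step 5

Assumption: (2E,6E)-farnesol of high geometric purity and 4-iodo-3-methylphenol are taken as commercial. Locants O1–C8a are those of the chroman, and C1'–C12' are counted along the side chain from C2, with C12' the alkene carbon that bears two methyl groups.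

## Route

Step 1
Reactants: 1 (2E,6E)-farnesol
Product: 2 [(2R,3R)-3-[(3E)-4,8-dimethylnona-3,7-dien-1-yl]-3-methyloxiran-2-yl]methanol
Conditions: Ti(OiPr)4 (10 mol %), D-(−)-diethyl tartrate (12 mol %), t-BuOOH (2 equiv, decane), 4 Å MS, CH2Cl2, −20 °C
Reagents that add atoms: tert-butyl hydroperoxide, CC(C)(C)OO
Why: Katsuki–Sharpless asymmetric epoxidation; only the alkene next to the titanium-bound hydroxyl reacts, so the two remote alkenes are untouched. The D-(−)-tartrate series gives the (2R,3R)-epoxide of E-3-methyl-2-alken-1-ols (the L-(+)-series gives 2S,3S), and the fully substituted epoxide carbon is the later C2 (R).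

Step 2
Reactants: 2 [(2R,3R)-3-[(3E)-4,8-dimethylnona-3,7-dien-1-yl]-3-methyloxiran-2-yl]methanol
Product: 3 (3R,6E)-3,7,11-trimethyldodeca-6,10-diene-1,3-diol
Conditions: NaAlH2(OCH2CH2OCH3)2 (2.5 equiv), THF, 0 °C to rt; aq. potassium sodium tartrate
Reagents that add atoms: none
Why: Hydroxyl-directed reductive opening of a 2,3-epoxy alcohol; the alkoxyaluminate delivers hydride to the secondary epoxide carbon, which is also the less hindered one, so the 1,3-diol should result. The tertiary C–O bond is not touched, so the R configuration is retained.

Step 3
Reactants: 3 (3R,6E)-3,7,11-trimethyldodeca-6,10-diene-1,3-diol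
Product: 4 (3R,6E)-1-bromo-3,7,11-trimethyldodeca-6,10-dien-3-ol
Conditions: CBr4 (1.2 equiv), PPh3 (1.25 equiv), CH2Cl2, 0 °C
Reagents that add atoms: carbon tetrabromide, BrC(Br)(Br)Br
Why: Appel reaction; only the primary hydroxyl forms an alkoxyphosphonium ion that bromide can displace by SN2, while the tertiary hydroxyl is too hindered at 0 °C. The neutral medium spares the alkenes and the stereocentre.

Step 4
Reactants: 5 4-iodo-3-methylphenol
Product: 6 (4-iodo-3-methylphenoxy)triisopropylsilane
Conditions: i-Pr3SiCl (1.1 equiv), imidazole (2 equiv), DMF, rt
Reagents that add atoms: triisopropylsilyl chloride, CC(C)[Si](Cl)(C(C)C)C(C)C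
Why: Standard phenol silylation. The bulky aryl silyl ether is chosen because it should withstand carbonate at 100 °C, SeO2/t-BuOOH, MnO2, a Brønsted acid catalyst and a ruthenium carbene, and still fall to fluoride at the end.

Step 5
Reactants: 4 (3R,6E)-1-bromo-3,7,11-trimethyldodeca-6,10-dien-3-ol; 6 (4-iodo-3-methylphenoxy)triisopropylsilane
Product: 7 (2R)-2-[(3E)-4,8-dimethylnona-3,7-dien-1-yl]-2,8-dimethyl-6-(triisopropylsilyloxy)chromane
Conditions: Pd(OAc)2 (10 mol %), 2-dicyclohexylphosphino-2',6'-diisopropoxybiphenyl (RuPhos, 20 mol %), norbornene (1 equiv), Cs2CO3 (3 equiv), 1,4-dioxane, 100 °C; 4 (1.3 equiv) added slowly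
Reagents that add atoms: none
Why: Proposed new method: zerovalent palladium inserts into the C–I bond of 6, norbornene carbopalladation followed by C–H palladation at the only free ortho carbon (the later C4a) gives the aryl–norbornyl palladacycle, and this takes up the primary C–Br bond of 4 by SN2-type oxidative addition to tetravalent palladium and forms C4–C4a by reductive elimination. With both ortho positions now occupied (C8 methyl and C4 chain) norbornene is expelled by β-carbon elimination, the arylpalladium at C8a binds the tethered C2 alkoxide, and C(aryl)–O reductive elimination from the seven-membered oxapalladacycle closes the six-membered ring B. The closest known reaction types are the Catellani annulation of aryl iodides with epoxides to 2,3-dihydrobenzofurans (same ortho-alkylation and ipso C–O termination, one ring atom fewer) and the palladium-catalysed intramolecular etherification of aryl halides by tertiary alcohols to 2,2-dialkylchromans; new is their merger with a γ-bromo tertiary alcohol as the bifunctional partner. No stereocentre is created: none of the four bonds at C2 is broken, so the R configuration from step 1 is carried into 7 unchanged. Site selectivity on ring A is secured by the C8 methyl group, which blocks the second ortho position and provides the ortho effect that drives norbornene extrusion. β-Hydride elimination of the palladium alkoxide is excluded because C2 bears no hydrogen, and the bulky electron-rich biarylphosphine is chosen because it tolerates the norbornene cycle and speeds C–O reductive elimination. The trisubstituted alkenes of 4 cannot compete with strained norbornene for arylpalladium, and a Heck closure from C8a onto C3'=C4' would need an eight-membered or larger ring.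

Step 6
Reactants: 7 (2R)-2-[(3E)-4,8-dimethylnona-3,7-dien-1-yl]-2,8-dimethyl-6-(triisopropylsilyloxy)chromane
Product: 9 (2E,6E)-2,6-dimethyl-9-[(2R)-2,8-dimethyl-6-(triisopropylsilyloxy)chroman-2-yl]nona-2,6-dienal, via allylic alcohol 8 (not isolated)
Conditions: SeO2 (0.3 equiv), t-BuOOH (3 equiv), salicylic acid (0.1 equiv), CH2Cl2, 0 °C to rt; filtration, concentration; then MnO2 (20 equiv), CH2Cl2, rt
Reagents that add atoms: tert-butyl hydroperoxide, CC(C)(C)OO (terminal oxygen source); selenium dioxide, O=[Se]=O (oxygen relay)
Why: Catalytic SeO2 allylic oxidation (ene reaction, then [2,3]-sigmatropic shift) prefers the most accessible terminal isopropylidene group and by its mechanism oxidises only the methyl group trans to the chain, which fixes C7'=C8' as E. MnO2 then converges the alcohol/aldehyde mixture on enal 9 and should touch no other group.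

Step 7
Reactants: 9 (2E,6E)-2,6-dimethyl-9-[(2R)-2,8-dimethyl-6-(triisopropylsilyloxy)chroman-2-yl]nona-2,6-dienal
Product: 11 (4R,5E,9E)-5,9-dimethyl-12-[(2R)-2,8-dimethyl-6-(triisopropylsilyloxy)chroman-2-yl]dodeca-1,5,9-trien-4-ol, via pinacol borate 10 (not isolated)
Conditions: CH2=CHCH2B(pin) (1.3 equiv), (R)-3,3'-bis(2,4,6-triisopropylphenyl)-1,1'-binaphthyl-2,2'-diyl hydrogen phosphate [(R)-TRIP, 5 mol %], toluene, −30 °C; aq. NaHCO3
Reagents that add atoms: allylboronic acid pinacol ester, C=CCB1OC(C)(C)C(C)(C)O1
Why: Chiral phosphoric acid-catalysed allylboration through a closed chair transition state in which the acid hydrogen-bonds to a boronate oxygen and to the formyl hydrogen. By analogy with aryl and alkenyl aldehydes the (R)-acid should send allyl to the Re face, which here gives 9'R; C2 is nine bonds away, so control is by the catalyst alone.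

Step 8
Reactants: 11 (4R,5E,9E)-5,9-dimethyl-12-[(2R)-2,8-dimethyl-6-(triisopropylsilyloxy)chroman-2-yl]dodeca-1,5,9-trien-4-ol
Product: 12 (5R,6E,10E)-2,6,10-trimethyl-13-[(2R)-2,8-dimethyl-6-(triisopropylsilyloxy)chroman-2-yl]trideca-2,6,10-trien-5-ol
Conditions: 2-methylbut-2-ene (large excess), CH2Cl2, second-generation Hoveyda–Grubbs catalyst (5 mol %), 35 °C, sealed tube
Reagents that add atoms: 2-methylbut-2-ene, CC=C(C)C
Why: Olefin cross metathesis; the monosubstituted terminal alkene is the only one that loads the ruthenium carbene readily, and the excess partner caps it as the isopropylidene with loss of propene. The trisubstituted alkenes C3'=C4' and C7'=C8' and the free hydroxyl are expected to be inert, and no stereocentre is touched.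

Step 9
Reactants: 12 (5R,6E,10E)-2,6,10-trimethyl-13-[(2R)-2,8-dimethyl-6-(triisopropylsilyloxy)chroman-2-yl]trideca-2,6,10-trien-5-ol
Product: 13 sargachromanol C
Conditions: Bu4NF (1.2 equiv), AcOH (1.2 equiv), THF, 0 °C, argon
Reagents that add atoms: none
Why: Fluoride-induced cleavage of the aryl silyl ether. Acetic acid protonates the phenoxide as it forms, so the electron-rich chromanol is not left open to air oxidation and the 1,5-dien-3-ol never meets a strong base.

## Compound list

1 | (2E,6E)-farnesol | CC(C)=CCC/C(C)=C/CC/C(C)=C/CO | starting material
2 | [(2R,3R)-3-[(3E)-4,8-dimethylnona-3,7-dien-1-yl]-3-methyloxiran-2-yl]methanol | CC(C)=CCC/C(C)=C/CC[C@@]1(C)O[C@@H]1CO | intermediate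
3 | (3R,6E)-3,7,11-trimethyldodeca-6,10-diene-1,3-diol | CC(C)=CCC/C(C)=C/CC[C@@](C)(O)CCO | intermediate
4 | (3R,6E)-1-bromo-3,7,11-trimethyldodeca-6,10-dien-3-ol | CC(C)=CCC/C(C)=C/CC[C@@](C)(O)CCBr | intermediate
5 | 4-iodo-3-methylphenol | Cc1cc(O)ccc1I | starting material
6 | (4-iodo-3-methylphenoxy)triisopropylsilane | Cc1cc(O[Si](C(C)C)(C(C)C)C(C)C)ccc1I | intermediate
7 | (2R)-2-[(3E)-4,8-dimethylnona-3,7-dien-1-yl]-2,8-dimethyl-6-(triisopropylsilyloxy)chromane | CC(C)=CCC/C(C)=C/CC[C@]1(C)CCc2cc(O[Si](C(C)C)(C(C)C)C(C)C)cc(C)c2O1 | intermediate
8 | (2E,6E)-2,6-dimethyl-9-[(2R)-2,8-dimethyl-6-(triisopropylsilyloxy)chroman-2-yl]nona-2,6-dien-1-ol | OC/C(C)=C/CC/C(C)=C/CC[C@]1(C)CCc2cc(O[Si](C(C)C)(C(C)C)C(C)C)cc(C)c2O1 | intermediate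
9 | (2E,6E)-2,6-dimethyl-9-[(2R)-2,8-dimethyl-6-(triisopropylsilyloxy)chroman-2-yl]nona-2,6-dienal | O=C/C(C)=C/CC/C(C)=C/CC[C@]1(C)CCc2cc(O[Si](C(C)C)(C(C)C)C(C)C)cc(C)c2O1 | intermediate
10 | pinacol borate (O-Bpin derivative) of 11 | C=CC[C@@H](OB1OC(C)(C)C(C)(C)O1)/C(C)=C/CC/C(C)=C/CC[C@]2(C)CCc3cc(O[Si](C(C)C)(C(C)C)C(C)C)cc(C)c3O2 | intermediate
11 | (4R,5E,9E)-5,9-dimethyl-12-[(2R)-2,8-dimethyl-6-(triisopropylsilyloxy)chroman-2-yl]dodeca-1,5,9-trien-4-ol | C=CC[C@@H](O)/C(C)=C/CC/C(C)=C/CC[C@]1(C)CCc2cc(O[Si](C(C)C)(C(C)C)C(C)C)cc(C)c2O1 | intermediate
12 | (5R,6E,10E)-2,6,10-trimethyl-13-[(2R)-2,8-dimethyl-6-(triisopropylsilyloxy)chroman-2-yl]trideca-2,6,10-trien-5-ol | CC(C)=CC[C@@H](O)/C(C)=C/CC/C(C)=C/CC[C@]1(C)CCc2cc(O[Si](C(C)C)(C(C)C)C(C)C)cc(C)c2O1 | intermediate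
13 | sargachromanol C, (2R)-2-[(3E,7E,9R)-9-hydroxy-4,8,12-trimethyltrideca-3,7,11-trien-1-yl]-2,8-dimethylchroman-6-ol | CC(C)=CC[C@@H](O)/C(C)=C/CC/C(C)=C/CC[C@]1(C)CCc2cc(O)cc(C)c2O1 | target

## Step count and least certain steps

Total step count: 9. Longest linear sequence: 8 (steps 1, 2, 3, 5, 6, 7, 8, 9). Step 4 is the only branch.

**Step 5 (key step, proposed new method).** Several processes can compete with the planned cascade:
- Bromide 4 may be consumed by base-induced four-membered ether closure or Grob-type fragmentation before it meets the palladacycle.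
- The palladacycle may collapse with retention of the bicyclic mediator if oxidative addition of the alkyl bromide is slow.
- The cycle may terminate at C8a by reduction instead of C–O bond formation, because C–O reductive elimination from divalent palladium is intrinsically slow.
- The silyl ether may be partly lost at 100 °C.

The fallback keeps the retention logic at C2 but builds the two bonds one at a time with known reactions. It sets out from 4 and comes back at 7. 3-Bromo-5-methylphenol F1 is chlorinated para to the hydroxyl group (SO2Cl2, CH2Cl2, 0 °C), the position that 3,5-disubstituted phenols halogenate, to give 3-bromo-4-chloro-5-methylphenol F2. Silylation (i-Pr3SiCl, imidazole, DMF) gives (3-bromo-4-chloro-5-methylphenoxy)triisopropylsilane F3. A nickel-catalysed reductive cross-electrophile coupling (NiI2, 4,4'-dimethoxy-2,2'-bipyridine, Zn, NaI, DMPU, 60 °C) tolerates free alcohols and aryl chlorides. It joins the aryl C–Br bond of F3 to the alkyl C–Br bond of 4 and gives the chloroarene alcohol F4. A Buchwald–Hartwig-type intramolecular etherification (Pd(OAc)2, 2-(di-tert-butylphosphino)-1,1'-binaphthyl, Cs2CO3, toluene, 80 °C) then closes ring B to 7 without touching C2.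

**Step 6.** The likely problems are imperfect site selectivity between the terminal isopropylidene and the internal C3'=C4' alkene (oxidation at C5'), incomplete conversion, and over-oxidation. The fallback builds C7'=C8' instead of oxidising a C–H bond. It sets out from 7 and comes back at 9. Cross metathesis of the terminal isopropylidene group of 7 with methacrolein (second-generation Hoveyda–Grubbs catalyst, CH2Cl2, 40 °C) should exchange the dimethyl terminus for the E-configured 2-methylenal. The internal alkene, flanked by two long chains, stays out of the cycle. No compound outside the list is made (entry F0).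

**Step 7.** Facial selectivity may be insufficient, for example through an uncatalysed background allylboration. The sense of induction is assigned only by analogy. It would be checked on 11 by Mosher ester analysis, and the antipodal acid is equally available. Any erosion matters because the 9'-epimers cannot be expected to separate. The fallback sets C9' by hydride delivery instead of C–C bond formation. It sets out from 9 and comes back at 11. CH2=CHCH2MgBr (THF, −78 °C) adds to 9 to give the 9'-epimeric alcohols F5. MnO2 (CH2Cl2, rt) oxidises them under neutral conditions to the cross-conjugated ketone F6. Corey–Bakshi–Shibata reduction follows, with (S)-5,5-diphenyl-2-methyl-3,4-propano-1,3,2-oxazaborolidine and BH3·SMe2 (THF, −40 °C). It places hydride so that the α-methylalkenyl group acts as the large substituent, which corresponds to 9'R.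

**Step 8.** Ruthenium hydride species formed by catalyst decay may cause migration of the terminal alkene or redox isomerisation of the allylic alcohol. Self-metathesis may compete if the partner is lost from the warm solution. The fallback delivers the intact linear prenyl group and bypasses steps 7 and 8. It sets out from 9 and comes back at 12. 3-Methylbut-2-en-1-yl methyl carbonate F7 (one step from the commercial alcohol and ClCO2CH3) undergoes copper-catalysed γ-selective borylation (CuCl, Xantphos, KOtBu, B2pin2, THF) to give the tertiary allylboronate 2-(2-methylbut-3-en-2-yl)-4,4,5,5-tetramethyl-1,3,2-dioxaborolane F8. This adds to 9 through its unsubstituted γ-carbon under the same (R)-phosphoric acid catalysis. The product is the pinacol borate F9, which is hydrolysed on work-up to 12.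

## Further compounds

F1 | step 5 | 3-bromo-5-methylphenol | Cc1cc(O)cc(Br)c1
F2 | step 5 | 3-bromo-4-chloro-5-methylphenol | Cc1cc(O)cc(Br)c1Cl
F3 | step 5 | (3-bromo-4-chloro-5-methylphenoxy)triisopropylsilane | Cc1cc(O[Si](C(C)C)(C(C)C)C(C)C)cc(Br)c1Cl
F4 | step 5 | (3R,6E)-1-[2-chloro-3-methyl-5-(triisopropylsilyloxy)phenyl]-3,7,11-trimethyldodeca-6,10-dien-3-ol | CC(C)=CCC/C(C)=C/CC[C@@](C)(O)CCc1cc(O[Si](C(C)C)(C(C)C)C(C)C)cc(C)c1Cl
F0 | step 6 | none | none
F5 | step 7 | (5E,9E)-5,9-dimethyl-12-[(2R)-2,8-dimethyl-6-(triisopropylsilyloxy)chroman-2-yl]dodeca-1,5,9-trien-4-ol, both epimers at C4 | C=CCC(O)/C(C)=C/CC/C(C)=C/CC[C@]1(C)CCc2cc(O[Si](C(C)C)(C(C)C)C(C)C)cc(C)c2O1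
F6 | step 7 | (5E,9E)-5,9-dimethyl-12-[(2R)-2,8-dimethyl-6-(triisopropylsilyloxy)chroman-2-yl]dodeca-1,5,9-trien-4-one | C=CCC(=O)/C(C)=C/CC/C(C)=C/CC[C@]1(C)CCc2cc(O[Si](C(C)C)(C(C)C)C(C)C)cc(C)c2O1
F7 | step 8 | 3-methylbut-2-en-1-yl methyl carbonate | COC(=O)OCC=C(C)C
F8 | step 8 | 2-(2-methylbut-3-en-2-yl)-4,4,5,5-tetramethyl-1,3,2-dioxaborolane | C=CC(C)(C)B1OC(C)(C)C(C)(C)O1
F9 | step 8 | pinacol borate (O-Bpin derivative) of 12 | CC(C)=CC[C@@H](OB1OC(C)(C)C(C)(C)O1)/C(C)=C/CC/C(C)=C/CC[C@]2(C)CCc3cc(O[Si](C(C)C)(C(C)C)C(C)C)cc(C)c3O2
A1 | alternative 1 | [(2E,4R)-4-(tert-butyldimethylsilyloxy)-3,7-dimethylocta-2,6-dien-1-yl]sulfonylbenzene | CC(C)=CC[C@@H](O[Si](C)(C)C(C)(C)C)/C(C)=C/CS(=O)(=O)c1ccccc1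
A2 | alternative 1 | (2R)-2-[(3E)-5-bromo-4-methylpent-3-en-1-yl]-2,8-dimethyl-6-(triisopropylsilyloxy)chromane | BrC/C(C)=C/CC[C@]1(C)CCc2cc(O[Si](C(C)C)(C(C)C)C(C)C)cc(C)c2O1
A3 | alternative 1 | C6'-phenylsulfonyl derivative of the 9'-O-TBS, 6-O-TIPS protected target (C6' unassigned) | CC(C)=CC[C@@H](O[Si](C)(C)C(C)(C)C)/C(C)=C/C(C/C(C)=C/CC[C@]1(C)CCc2cc(O[Si](C(C)C)(C(C)C)C(C)C)cc(C)c2O1)S(=O)(=O)c1ccccc1
A4 | alternative 2 | 2-[(2E,6E,10E,12R)-12-hydroxy-3,7,11,15-tetramethylhexadeca-2,6,10,14-tetraen-1-yl]-6-methylbenzene-1,4-diol | CC(C)=CC[C@@H](O)/C(C)=C/CC/C(C)=C/CC/C(C)=C/Cc1cc(O)cc(C)c1O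
A5 | alternative 3 | 2-methyl-6-methylidene-4-(triisopropylsilyloxy)cyclohexa-2,4-dien-1-one | C=C1C=C(O[Si](C(C)C)(C(C)C)C(C)C)C=C(C)C1=O
A6 | alternative 3 | (5E)-2,6,10-trimethylundeca-1,5,9-triene | C=C(C)CC/C=C(\C)CCC=C(C)C
A7 | alternative 3 | racemic 2-[(3E)-4,8-dimethylnona-3,7-dien-1-yl]-2,8-dimethyl-6-(triisopropylsilyloxy)chromane | CC(C)=CCC/C(C)=C/CCC1(C)CCc2cc(O[Si](C(C)C)(C(C)C)C(C)C)cc(C)c2O1
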